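The readings are calculated with made-up constants; noise was put on by code.

You cannot read product at 27.0% of the substrate charged as substrate used up, yet Saturday's run stands at that reading at 20.0 min and at 30.0 min. Nor did product use up the partner: that run made 5.40 mM against 18 mM of partner charged, if one partner goes into each product.

| setting | Sunday's | Tuesday's | Saturday's | flask |
|---|---|---|---|---|
| substrate | 0.010 M | 0.010 M | 0.020 M | 0.010 M |
| partner | 0.0090 M | 0.036 M | 0.018 M | 0.0180 M |
| free catalyst | 50 µM | 50 µM | 50 µM | 50 µM |
| remark | run made earlier | run made earlier | run made earlier |  |

- Sunday's (time / min: product / %): 2.50: 14.3; 4.00: 19.7; 6.00: 25.9; 10.0: 29.5; 20.0: 30.7; 30.0: 31.1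
- Tuesday's (time / min: product / %): 5.00: 39.1; 10.0: 61.5; 15.0: 69.7; 20.0: 70.4; 25.0: 71.0; 30.0: 71.5
- Saturday's (time / min: product / %): 2.50: 10.1; 8.00: 23.4; 15.0: 26.7; 20.0: 27.0; 30.0: 27.0

(readings scatter by 0.3 percentage points)

* apparent order in partner when 30% of the substrate are converted (percent change of the rate of making product for one percent more partner charged)
* apparent order in free catalyst when 30% of the substrate are converted (percent change of the rate of making product for one percent more free catalyst charged)

- no earlier run changes the charge of free catalyst; that part of a forecast is a guess

Divide the product at the last reading by the partner charged and call this y. Sunday's run gives 0.346, Tuesday's 0.199 and Saturday's 0.300. Between Sunday's and Tuesday's runs the product at the stop rises with the partner charge, yet y falls, so I read each stop as partner gone, with 28.8 mM of Tuesday's charge lost on a path that makes no product.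

The flask has Sunday's and Tuesday's substrate, and its partner charge is their geometric mean, so I take the geometric mean of their y: 0.262. This partner yield, product at the stop per partner charged, is what I carry.

Saturday's run is the neighbour, with the flask's partner charge and twice its substrate. I place the flask's stop at 4.72 mM, lower than Saturday's 5.40 mM. My reading is that y is lower in the flask because its smaller substrate charge gives the product path less speed against the same loss. The asked conversion lies 63.6% of the way to that stop, so the flask is still running there, but I reckon no order of my own.

The forecast says 1.3 in partner and 2.2 in free catalyst, and it reads the stop differently from me: “Catalyst appears to be lost per turnover”.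

The flask gives 0.90 and 1.7, each lower than forecast.

    partner + catalyst intermediate A → catalyst intermediate B (k = 3950 /M/min)
    catalyst intermediate C → free catalyst + product (k = 61.3 /min)
    substrate + free catalyst → catalyst intermediate A (k = 7420 /M/min)
    catalyst intermediate B → by-product + catalyst intermediate C (k = 58.5 /min)
    partner → decomposed reagent (k = 0.210 /min)

In the flask, partner left by two steps at once: decomposition reached the midpoint of its turnover up to 30.0 min at 2.30 min, and the step from partner and catalyst intermediate A to catalyst intermediate B reached its midpoint at 3.54 min. By 15.0 min partner, the limiting reagent, stood at 0.607% of its charge, and catalyst intermediate A, the resting state, held 97.4% of the catalyst. At 30.0 min the flask's partner yield stood at 0.275, lower than the 0.300 read from Saturday's run.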